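Ring A is opened at the C1–C2 bond (vinylic CH to the quaternary carbon) and the C3–C4 bond (its two CH2 groups). A temporary Si–O tether joins the vinylic silicon on C1 of a ring-B bis-exocyclic diene to the allylic alcohol that is the C2 methyl in oxidised form, so that one intramolecular Diels–Alder reaction unites the aryl-bearing half with the terpene half, closes ring A and creates quaternary C2. The feature exploited is the C1=C8a alkene next to the C4a–H stereocentre in ring A: it is the anti SE2′ protodesilylation product of the C1-silyl Δ4a(8a) cycloadduct.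

Key step: step 11

Remark: decalin numbering is used for the terpene part (ring A: C1 vinylic CH, C2 quaternary C, C3 and C4 CH2, C4a ring-fusion CH, C8a ring-fusion alkene carbon; ring B: C5 bearing CMe2OH, C6, C7, C8 bearing CH3), the benzylic carbon is called Cα, and commercial (R)-citronellal of high enantiomeric purity is assumed.

Step 1
Reactants: 1 (R)-citronellal, (3R)-3,7-dimethyloct-6-enal
Product: 3 (3R)-3,7-dimethyloct-6-en-1-yne, via alkenyl nonaflate 2 (not isolated)
Conditions: C4F9SO2F, P2-Et phosphazene base [EtN=P(NMe2)2N=P(NMe2)3] (2.2 equiv), DMF, −30 → 23 °C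
Reagents that add atoms: none
Why: Enolisation and O-sulfonylation give the alkenyl nonaflate, from which the phosphazene base eliminates nonaflate (one-pot aldehyde-to-alkyne conversion without homologation, a vinyl sulfonate elimination); the C3 stereocentre (later C8) is not involved.

Step 2
Reactants: 3 (3R)-3,7-dimethyloct-6-en-1-yne
Product: 4 (3S)-2,2-dimethyl-3-[(3R)-3-methylpent-4-yn-1-yl]oxirane
Conditions: L-fructose-derived Shi ketone (0.3 equiv), KHSO5 (Oxone), K2CO3, Bu4NHSO4, MeCN–CH2(OMe)2, aq. Na2B4O7 buffer, 0 °C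
Reagents that add atoms: potassium peroxymonosulfate (KHSO5, Oxone), [K+].[O-]S(=O)(=O)OO
Why: Shi asymmetric epoxidation: the chiral dioxirane transfers oxygen to the trisubstituted alkene through a spiro transition state, the L-fructose-derived ketone should give the (S)-epoxide, and the alkyne is inert to the dioxirane.

Step 3
Reactants: 4 (3S)-2,2-dimethyl-3-[(3R)-3-methylpent-4-yn-1-yl]oxirane
Product: 5 (3S,6R)-3-ethenyl-2,6-dimethyloct-7-yn-2-ol
Conditions: CH2=CHMgBr (4 equiv), CuI (30 mol%), THF, −30 → 0 °C; aq. NH4Cl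
Reagents that add atoms: vinylmagnesium bromide, C=C[Mg]Br
Why: Copper-catalysed SN2 opening of the epoxide at its secondary carbon with inversion sets the C5 stereocentre and frees the tertiary alcohol; the first equivalent of Grignard reagent only turns the alkyne into its magnesium acetylide.

Step 4
Reactants: 5 (3S,6R)-3-ethenyl-2,6-dimethyloct-7-yn-2-ol
Product: 6 {[(3S,6R)-3-ethenyl-2,6-dimethyloct-7-yn-2-yl]oxy}triethylsilane
Conditions: Et3SiOTf, 2,6-lutidine, CH2Cl2, −78 → 0 °C
Reagents that add atoms: triethylsilyl trifluoromethanesulfonate, CC[Si](CC)(CC)OS(=O)(=O)C(F)(F)F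
Why: Silylation of the hindered tertiary alcohol with a silyl triflate; the terminal alkyne is untouched.

Step 5
Reactants: 6 {[(3S,6R)-3-ethenyl-2,6-dimethyloct-7-yn-2-yl]oxy}triethylsilane
Product: 7 N,N-diethyl-1,1-dimethyl-1-[(3R,6S)-6-ethenyl-3,7-dimethyl-7-(triethylsilyloxy)oct-1-yn-1-yl]silanamine
Conditions: n-BuLi, THF, −78 °C; ClSiMe2NEt2, −78 → 23 °C; filtered under Ar, used crude
Reagents that add atoms: chloro(diethylamino)dimethylsilane, CCN(CC)[Si](C)(C)Cl
Why: The lithium acetylide displaces chloride, the better leaving group, at silicon and leaves the Si–N bond as the handle for the later tether.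

Step 6
Reactants: 7 N,N-diethyl-1,1-dimethyl-1-[(3R,6S)-6-ethenyl-3,7-dimethyl-7-(triethylsilyloxy)oct-1-yn-1-yl]silanamine
Product: 8 N,N-diethyl-1,1-dimethyl-1-{(E)-[(2R,5S)-2-methyl-6-methylidene-5-[2-(triethylsilyloxy)propan-2-yl]cyclohexylidene]methyl}silanamine
Conditions: Pd(OAc)2 (5 mol%), N,N′-bis(benzylidene)ethylenediamine (6 mol%), PhH, 65 °C; Celite filtration under Ar, used at once
Reagents that add atoms: none
Why: Palladium-catalysed enyne cycloisomerisation (Alder-ene type, 6-exo closure of ring B): cis addition across the alkyne joins C8a to the vinyl CH (C4a), and β-hydride loss from C4a–H, the only β-hydrogen, should give the 1,2-bis(alkylidene)cyclohexane with silicon trans to the new C8a–C4a bond (E).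

Step 7
Reactants: 9 3,5-dimethoxyphenol; 10 (E)-5-methylhex-2-enal
Product: 11 (4S)-5,7-dimethoxy-4-(2-methylpropyl)-3,4-dihydro-2H-chromen-2-ol (anomeric mixture)
Conditions: (R)-α,α-diphenylprolinol trimethylsilyl ether (20 mol%), PhCO2H (20 mol%), PhMe, 0 → 23 °C
Reagents that add atoms: none
Why: Iminium-catalysed Friedel–Crafts alkylation followed by hemiacetal closure: the arene attacks the β-carbon of the E-iminium ion on the face opposite the CPh2(OSiMe3) group of the (R)-catalyst, which should set the (S) benzylic centre Cα; any para-alkylated open-chain regioisomer converges in step 8.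

Step 8
Reactants: 11 (4S)-5,7-dimethoxy-4-(2-methylpropyl)-3,4-dihydro-2H-chromen-2-ol
Product: 12 (3S)-5-methyl-3-(2,4,6-trimethoxyphenyl)hexanal
Conditions: MeI, K2CO3, DMF, 23 °C
Reagents that add atoms: iodomethane, CI
Why: Williamson methylation of the phenoxide of the ring-opened hydroxy aldehyde drains the lactol equilibrium and gives the symmetric 2,4,6-trimethoxyphenyl group.

Step 9
Reactants: 12 (3S)-5-methyl-3-(2,4,6-trimethoxyphenyl)hexanal
Product: 13 (3R)-5-methyl-2-methylidene-3-(2,4,6-trimethoxyphenyl)hexanal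
Conditions: 37% aq. CH2O, pyrrolidine (10 mol%), EtCO2H (10 mol%), i-PrOH, 45 °C
Reagents that add atoms: formaldehyde, C=O
Why: Amine-catalysed α-methylenation (Mannich condensation and elimination through the enamine); the descriptor at Cα changes only by CIP priority, not in space.

Step 10
Reactants: 13 (3R)-5-methyl-2-methylidene-3-(2,4,6-trimethoxyphenyl)hexanal
Product: 14 (3S)-5-methyl-2-methylidene-3-(2,4,6-trimethoxyphenyl)hexan-1-ol
Conditions: NaBH4, CeCl3·7H2O, MeOH, −20 °C
Reagents that add atoms: none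
Why: Luche 1,2-reduction of the enal gives the allylic alcohol whose CH2O carbon is the future C2 methyl group.

Step 11
Reactants: 8 the (E)-dienyl aminosilane; 14 the allylic alcohol
Product: 16 Diels–Alder adduct (Δ4a(8a)-octalin with a cis-fused 2,2-dimethyl-1-oxa-2-silacyclopentane across C1–C2), via silyl ether triene 15 (not isolated)
Conditions: PhMe, 60 °C (Ar stream, −Et2NH); then 140 °C (sealed), 2,6-di-tert-butyl-4-methylphenol (cat.)
Reagents that add atoms: none
Why: Alcoholysis of the Si–N bond by 14 forms the silyl ether 15, which undergoes a concerted thermal intramolecular [4+2] cycloaddition between the bis-exocyclic diene (C4=C4a–C8a=C1) and the unactivated 1,1-disubstituted alkene (C2=C3); the closest known reaction type is the Diels–Alder reaction through a temporary silicon connection (dienylsilyl ether of an allylic alcohol). Ring A closes by suprafacial [4+2] addition, and the five-membered 1-oxa-2-silacyclopentane closes at the same time in the fused mode of a type 1 intramolecular Diels–Alder reaction with a three-atom tether. The tether alone fixes the regiochemistry (C1–C2 and C3–C4), which an untethered 1-silyl diene would not give, and lets the unactivated alkene react. Facial selectivity on the diene is secured by the C8 methyl, held pseudoaxial by allylic 1,3-strain with the E vinylic silicon, and by the C5 CMe2OSiEt3 group, both on the same face, so the dienophile should add to the opposite face. The short tether takes the endo position and the bulky CH(i-Bu)Ar group the exo position, which gives the cis-fused oxasilolane and so places the CH2O group on C2 syn to silicon on C1. Cα is carried in unchanged from 14.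

Step 12
Reactants: 16 the Diels–Alder adduct
Product: 18 [(2R,4aR,5S,8R)-5-(2-hydroxypropan-2-yl)-8-methyl-2-[(1S)-3-methyl-1-(2,4,6-trimethoxyphenyl)butyl]-2,3,4,4a,5,6,7,8-octahydronaphthalen-2-yl]methanol, via silyl trifluoroacetate 17 (not isolated)
Conditions: CF3CO2H (3 equiv), CH2Cl2, −20 °C; then Bu4NF, THF, 23 °C
Reagents that add atoms: none
Why: Acid protodesilylation of the allylsilane (anti SE2′): the proton adds to C4a on the face opposite the C1–Si bond to give a β-silyl cation at C8a, loss of silicon moves the alkene to C1=C8a and sets C4a–H (C4 and the C5 substituent trans-diequatorial), and fluoride then cleaves the Si–O bonds of the silyl trifluoroacetate and of the triethylsilyl ether.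

Step 13
Reactants: 18 the diol
Product: 19 (2R,4aR,5S,8R)-5-(2-hydroxypropan-2-yl)-8-methyl-2-[(1R)-3-methyl-1-(2,4,6-trimethoxyphenyl)butyl]-2,3,4,4a,5,6,7,8-octahydronaphthalene-2-carbaldehyde
Conditions: Dess–Martin periodinane, CH2Cl2, 23 °C
Reagents that add atoms: none
Why: Dess–Martin oxidation of the primary neopentyl alcohol to the aldehyde; the tertiary alcohol cannot be oxidised (descriptors at C2 and Cα change by CIP priority only).

Step 14
Reactants: 19 the aldehyde
Product: 21 (2S,4aR,5S,8R)-5-(2-hydroxypropan-2-yl)-2,8-dimethyl-2-[(1S)-3-methyl-1-(2,4,6-trimethoxyphenyl)butyl]-2,3,4,4a,5,6,7,8-octahydronaphthalene, via hydrazone 20 (not isolated)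
Conditions: N2H4·H2O, diethylene glycol, 130 °C; then KOH, 200 °C (−H2O), Ar
Reagents that add atoms: none
Why: Wolff–Kishner reduction (Huang-Minlon conditions) of the non-enolisable aldehyde through its hydrazone turns the tether carbon into the C2 methyl group; an ionic route is chosen because a radical deoxygenation at this homoallylic carbon would risk 1,2-vinyl migration.

Step 15
Reactants: 21 the trimethoxyaryl compound
Product: 23 5-[(1S)-1-[(2S,4aR,5S,8R)-5-(2-hydroxypropan-2-yl)-2,8-dimethyl-2,3,4,4a,5,6,7,8-octahydronaphthalen-2-yl]-3-methylbutyl]-2,4,6-trimethoxybenzene-1,3-dicarbaldehyde, via amino alkoxide 22 (not isolated)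
Conditions: n-BuLi (2.1 equiv), TMEDA, THF, 0 °C; DMF (1.1 equiv), −78 °C; n-BuLi (2 equiv), −20 → 0 °C; DMF (excess), −78 → 0 °C; 1 M HCl
Reagents that add atoms: N,N-dimethylformamide, CN(C)C=O
Why: Directed ortho-metalation: each remaining aryl C–H lies between two methoxy groups and is lithiated (the tertiary alcohol is carried as its lithium alkoxide), the first DMF adduct stays as a lithium α-amino alkoxide that masks the aldehyde during the second lithiation and formylation, and acid work-up releases both formyl groups.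

Step 16
Reactants: 23 the dialdehyde trimethyl ether
Product: 24 5-[(1S)-1-[(2S,4aR,5S,8R)-5-(2-hydroxypropan-2-yl)-2,8-dimethyl-2,3,4,4a,5,6,7,8-octahydronaphthalen-2-yl]-3-methylbutyl]-2,4,6-trihydroxybenzene-1,3-dicarbaldehyde (target)
Conditions: NaSEt (12 equiv), DMF, 110 °C; then 1 M HCl, 0 °C
Reagents that add atoms: none
Why: Thiolate SN2 O-demethylation of the three aryl methyl ethers, each activated by an ortho formyl group, under basic conditions that spare the tertiary alcohol and the trisubstituted alkene; reversible thiolate addition to the aldehydes is undone on acidic work-up.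

Compound list
1 | (R)-citronellal, (3R)-3,7-dimethyloct-6-enal | C[C@H](CCC=C(C)C)CC=O | starting material
2 | (3R)-3,7-dimethylocta-1,6-dien-1-yl nonafluorobutane-1-sulfonate (E/Z mixture) | C[C@H](CCC=C(C)C)C=COS(=O)(=O)C(F)(F)C(F)(F)C(F)(F)C(F)(F)F | intermediate
3 | (3R)-3,7-dimethyloct-6-en-1-yne | C#C[C@H](C)CCC=C(C)C | intermediate
4 | (3S)-2,2-dimethyl-3-[(3R)-3-methylpent-4-yn-1-yl]oxirane | C#C[C@H](C)CC[C@@H]1OC1(C)C | intermediate
5 | (3S,6R)-3-ethenyl-2,6-dimethyloct-7-yn-2-ol | C#C[C@H](C)CC[C@@H](C=C)C(C)(C)O | intermediate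
6 | {[(3S,6R)-3-ethenyl-2,6-dimethyloct-7-yn-2-yl]oxy}triethylsilane | C#C[C@H](C)CC[C@@H](C=C)C(C)(C)O[Si](CC)(CC)CC | intermediate
7 | N,N-diethyl-1,1-dimethyl-1-[(3R,6S)-6-ethenyl-3,7-dimethyl-7-(triethylsilyloxy)oct-1-yn-1-yl]silanamine | CCN(CC)[Si](C)(C)C#C[C@H](C)CC[C@@H](C=C)C(C)(C)O[Si](CC)(CC)CC | intermediate
8 | N,N-diethyl-1,1-dimethyl-1-{(E)-[(2R,5S)-2-methyl-6-methylidene-5-[2-(triethylsilyloxy)propan-2-yl]cyclohexylidene]methyl}silanamine (Si cis to the CH(CH3) ring carbon) | CCN(CC)[Si](C)(C)/C=C1\[C@H](C)CC[C@H](C(C)(C)O[Si](CC)(CC)CC)C1=C | intermediate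
9 | 3,5-dimethoxyphenol | COc1cc(O)cc(OC)c1 | starting material
10 | (E)-5-methylhex-2-enal | CC(C)C/C=C/C=O | starting material
11 | (4S)-5,7-dimethoxy-4-(2-methylpropyl)-3,4-dihydro-2H-chromen-2-ol (anomeric mixture) | CC(C)C[C@H]1CC(O)Oc2cc(OC)cc(OC)c21 | intermediate
12 | (3S)-5-methyl-3-(2,4,6-trimethoxyphenyl)hexanal | CC(C)C[C@H](c1c(OC)cc(OC)cc1OC)CC=O | intermediate
13 | (3R)-5-methyl-2-methylidene-3-(2,4,6-trimethoxyphenyl)hexanal | CC(C)C[C@H](c1c(OC)cc(OC)cc1OC)C(=C)C=O | intermediate
14 | (3S)-5-methyl-2-methylidene-3-(2,4,6-trimethoxyphenyl)hexan-1-ol | CC(C)C[C@H](c1c(OC)cc(OC)cc1OC)C(=C)CO | intermediate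
15 | silyl ether triene: the (E)-dienyl(dimethyl)silyl ether formed from 8 and the primary hydroxyl of 14 | CC(C)C[C@H](c1c(OC)cc(OC)cc1OC)C(=C)CO[Si](C)(C)/C=C1\[C@H](C)CC[C@H](C(C)(C)O[Si](CC)(CC)CC)C1=C | intermediate
16 | Diels–Alder adduct: Δ4a(8a)-octalin with a cis-fused 2,2-dimethyl-1-oxa-2-silacyclopentane across C1–C2 (Si on C1 and OCH2 on C2 on the face opposite the C8 methyl and the C5 CMe2OSiEt3 group); C2 also bears the 3-methyl-1-(2,4,6-trimethoxyphenyl)butyl group with Cα as in 14 | CC(C)C[C@H](c1c(OC)cc(OC)cc1OC)[C@@]12CCC3=C([C@H](C)CC[C@@H]3C(C)(C)O[Si](CC)(CC)CC)[C@@H]1[Si](C)(C)OC2 | intermediate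
17 | silyl trifluoroacetate: 18 carrying CH2O–SiMe2–OCOCF3 on C2 and the triethylsilyl ether on the tertiary alcohol | CC(C)C[C@H](c1c(OC)cc(OC)cc1OC)[C@]1(CO[Si](C)(C)OC(=O)C(F)(F)F)C=C2[C@H](C)CC[C@H](C(C)(C)O[Si](CC)(CC)CC)[C@H]2CC1 | intermediate
18 | [(2R,4aR,5S,8R)-5-(2-hydroxypropan-2-yl)-8-methyl-2-[(1S)-3-methyl-1-(2,4,6-trimethoxyphenyl)butyl]-2,3,4,4a,5,6,7,8-octahydronaphthalen-2-yl]methanol | CC(C)C[C@H](c1c(OC)cc(OC)cc1OC)[C@]1(CO)C=C2[C@H](C)CC[C@H](C(C)(C)O)[C@H]2CC1 | intermediate
19 | (2R,4aR,5S,8R)-5-(2-hydroxypropan-2-yl)-8-methyl-2-[(1R)-3-methyl-1-(2,4,6-trimethoxyphenyl)butyl]-2,3,4,4a,5,6,7,8-octahydronaphthalene-2-carbaldehyde | CC(C)C[C@H](c1c(OC)cc(OC)cc1OC)[C@]1(C=O)C=C2[C@H](C)CC[C@H](C(C)(C)O)[C@H]2CC1 | intermediate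
20 | hydrazone of 19 | CC(C)C[C@H](c1c(OC)cc(OC)cc1OC)[C@]1(C=NN)C=C2[C@H](C)CC[C@H](C(C)(C)O)[C@H]2CC1 | intermediate
21 | (2S,4aR,5S,8R)-5-(2-hydroxypropan-2-yl)-2,8-dimethyl-2-[(1S)-3-methyl-1-(2,4,6-trimethoxyphenyl)butyl]-2,3,4,4a,5,6,7,8-octahydronaphthalene | CC(C)C[C@H](c1c(OC)cc(OC)cc1OC)[C@]1(C)C=C2[C@H](C)CC[C@H](C(C)(C)O)[C@H]2CC1 | intermediate
22 | dilithium amino alkoxide: 21 with one aryl position carrying CH(OLi)NMe2 and the tertiary alcohol as OLi | CC(C)C[C@H](c1c(OC)cc(OC)c(C(O[Li])N(C)C)c1OC)[C@]1(C)C=C2[C@H](C)CC[C@H](C(C)(C)O[Li])[C@H]2CC1 | intermediate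
23 | 5-[(1S)-1-[(2S,4aR,5S,8R)-5-(2-hydroxypropan-2-yl)-2,8-dimethyl-2,3,4,4a,5,6,7,8-octahydronaphthalen-2-yl]-3-methylbutyl]-2,4,6-trimethoxybenzene-1,3-dicarbaldehyde | CC(C)C[C@H](c1c(OC)c(C=O)c(OC)c(C=O)c1OC)[C@]1(C)C=C2[C@H](C)CC[C@H](C(C)(C)O)[C@H]2CC1 | intermediate
24 | 5-[(1S)-1-[(2S,4aR,5S,8R)-5-(2-hydroxypropan-2-yl)-2,8-dimethyl-2,3,4,4a,5,6,7,8-octahydronaphthalen-2-yl]-3-methylbutyl]-2,4,6-trihydroxybenzene-1,3-dicarbaldehyde | CC(C)C[C@H](c1c(O)c(C=O)c(O)c(C=O)c1O)[C@]1(C)C=C2[C@H](C)CC[C@H](C(C)(C)O)[C@H]2CC1 | target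

Total step count: 16. Longest linear sequence: 12 steps (steps 1–6, then 11–16); the aryl branch (steps 7–10) joins at step 11.

Steps most likely to fail

1. Step 11 (key cycloaddition). The unactivated 1,1-disubstituted alkene may react too slowly, so that dimerisation of the bis-exocyclic diene competes, or endo/exo control may erode and give the trans-fused oxasilolane with the wrong C1/C2 relationship. The fallback sets out from 13 and 8 and comes back at 18; it replaces the allyl ether tether by an acyloxysilane tether with an activated acrylate dienophile. Pinnick oxidation of 13 (NaClO2, NaH2PO4, 2-methylbut-2-ene, t-BuOH–H2O) should give (3R)-5-methyl-2-methylidene-3-(2,4,6-trimethoxyphenyl)hexanoic acid F1. F1 and 8 (PhMe, 23 °C, −Et2NH) should give the dienylsilyl acrylate F2, whose electron-poor alkene should close at 60–80 °C to the cis-fused silalactone cycloadduct F3. CF3CO2H and then Bu4NF should give the C2 carboxylic acid F4 with the transposed alkene, and LiAlH4 (THF, 65 °C) should reduce F4 to 18.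

2. Step 6 (ring-B cycloisomerisation). Six-membered ring closure next to the bulky C5 substituent may be slow, so that alkyne oligomerisation, loss of the Si–N bond or palladium hydride isomerisation of the diene into the ring takes over. The fallback sets out from 6 and comes back at 8; it uses a stoichiometric zirconocene bicyclisation in place of the palladium catalysis. n-BuLi and then ClSiMe2(O-i-Pr) should give the alkynyl(isopropoxy)dimethylsilane F5. Cp2Zr(n-Bu)2 (from Cp2ZrCl2 and n-BuLi, THF, −78 → 23 °C) should give the zirconabicycle F6. I2 (1 equiv, −78 °C) should cleave its alkyl–zirconium bond and i-PrOH/aq. NH4Cl its alkenyl–zirconium bond, to give the (E)-vinylsilane iodide F7 (CH2I on C4a). DBU (PhMe, 60 °C) should eliminate HI to the dienyl(isopropoxy)silane F8, and LiNEt2 (THF, 0 °C) should exchange isopropoxide for diethylamide at silicon to give 8.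

3. Step 15 (double formylation). The lithium amino alkoxide may collapse to the aldehyde, which then adds n-BuLi, or the second lithiation may stop short and leave mono-aldehyde. The fallback sets out from 21 and comes back at 23; it uses electrophilic bromination and halogen–lithium exchange in place of the two C–H lithiations. Et3SiOTf/2,6-lutidine should give the triethylsilyl ether F9, which keeps the tertiary alcohol from bromoetherification of the C1=C8a alkene. NBS (2.1 equiv, MeCN, 0 °C) should give the 3,5-dibromoaryl compound F10. t-BuLi (4.4 equiv, THF, −78 °C) and then DMF should give the dialdehyde triethylsilyl ether F11, and Bu4NF (THF, 23 °C) should give 23.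

Further compounds
F1 | step 11 | (3R)-5-methyl-2-methylidene-3-(2,4,6-trimethoxyphenyl)hexanoic acid | CC(C)C[C@H](c1c(OC)cc(OC)cc1OC)C(=C)C(=O)O
F2 | step 11 | dienylsilyl acrylate: (E)-dienyl(dimethyl)silyl ester of F1 | CC(C)C[C@H](c1c(OC)cc(OC)cc1OC)C(=C)C(=O)O[Si](C)(C)/C=C1\[C@H](C)CC[C@H](C(C)(C)O[Si](CC)(CC)CC)C1=C
F3 | step 11 | silalactone cycloadduct: 16 with C=O in place of the OCH2 carbon's CH2 (cis-fused 2,2-dimethyl-1-oxa-2-silacyclopentan-5-one) | CC(C)C[C@H](c1c(OC)cc(OC)cc1OC)[C@@]12CCC3=C([C@H](C)CC[C@@H]3C(C)(C)O[Si](CC)(CC)CC)[C@@H]1[Si](C)(C)OC2=O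
F4 | step 11 | (2R,4aR,5S,8R)-5-(2-hydroxypropan-2-yl)-8-methyl-2-[(1R)-3-methyl-1-(2,4,6-trimethoxyphenyl)butyl]-2,3,4,4a,5,6,7,8-octahydronaphthalene-2-carboxylic acid | CC(C)C[C@H](c1c(OC)cc(OC)cc1OC)[C@]1(C(=O)O)C=C2[C@H](C)CC[C@H](C(C)(C)O)[C@H]2CC1
F5 | step 6 | [(3R,6S)-6-ethenyl-3,7-dimethyl-7-(triethylsilyloxy)oct-1-yn-1-yl](isopropoxy)dimethylsilane | CC(C)O[Si](C)(C)C#C[C@H](C)CC[C@@H](C=C)C(C)(C)O[Si](CC)(CC)CC
F6 | step 6 | zirconabicycle: Cp2Zr bonded to C1 (silyl-bearing alkenyl carbon) and to the C4 methylene | CC(C)O[Si](C)(C)C1=C2[C@H](C)CC[C@H](C(C)(C)O[Si](CC)(CC)CC)C2C[Zr]1(C1C=CC=C1)C1C=CC=C1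
F7 | step 6 | (E)-vinylsilane iodide: analogue of 8 with Si(O-i-Pr)Me2 and CH(CH2I) in place of C=CH2 (C4a unassigned) | CC(C)O[Si](C)(C)/C=C1\[C@H](C)CC[C@H](C(C)(C)O[Si](CC)(CC)CC)C1CI
F8 | step 6 | dienyl(isopropoxy)dimethylsilane: analogue of 8 with O-i-Pr in place of NEt2 | CC(C)O[Si](C)(C)/C=C1\[C@H](C)CC[C@H](C(C)(C)O[Si](CC)(CC)CC)C1=C
F9 | step 15 | triethylsilyl ether of 21 | CC(C)C[C@H](c1c(OC)cc(OC)cc1OC)[C@]1(C)C=C2[C@H](C)CC[C@H](C(C)(C)O[Si](CC)(CC)CC)[C@H]2CC1
F10 | step 15 | 3,5-dibromo-2,4,6-trimethoxyphenyl analogue of F9 | CC(C)C[C@H](c1c(OC)c(Br)c(OC)c(Br)c1OC)[C@]1(C)C=C2[C@H](C)CC[C@H](C(C)(C)O[Si](CC)(CC)CC)[C@H]2CC1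
F11 | step 15 | triethylsilyl ether of 23 | CC(C)C[C@H](c1c(OC)c(C=O)c(OC)c(C=O)c1OC)[C@]1(C)C=C2[C@H](C)CC[C@H](C(C)(C)O[Si](CC)(CC)CC)[C@H]2CC1
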